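**Retrosynthetic overview**
1. Feature: the target is a head-to-tail pseudo-dimer of one unit, ArCH2–CH(CH3)–O–C(=O)–CH2–CH(CH3)–OH. Each 3-hydroxybutanoyl unit (B and D) is C2–C4 from propylene oxide plus carbonyl C1 from CO, and each arylpropan-2-ol chain (rings A and C) is the same epoxide on an arene. All four stereocentres are therefore the CH(CH3)–O carbon of (R)-propylene oxide.
2. Last disconnection: the aryl ester between the ring C carboxyl carbon and O3 of unit B, giving alcohol 5 (ring A plus unit B) and acid 9 (ring C plus unit D). Four benzyl ethers and one benzyl carbonate fall together at the end.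
3. Acid 9 is 5 itself after O-protection and introduction of the carboxyl carbon on the ring carbon next to the side chain (Vilsmeier–Haack formylation, Pinnick oxidation). One key step thus supplies both hydroxybutanoate units.
4. 5 comes from carbinol 4, (R)-propylene oxide and CO by cobalt-catalysed alkoxycarbonylation (C1–C2 bond of the butanoate and the ester C–O bond). 4 comes from the aryl Grignard reagent of 1 and (R)-propylene oxide.
5. No ring is formed in the route: both benzene rings are bought as bromide 1.

Key step: step 2

Remark: 5 is prepared once and divided. One portion goes through steps 3 to 5 to acid 9, the other is the alcohol partner in step 6. Bromide 1, both enantiomers of propylene oxide and CO are taken as commercial.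

**Step 1**
Reactants: 1 1,3-bis(benzyloxy)-5-bromobenzene; 2 (R)-propylene oxide
Product: 4 (R)-1-[3,5-bis(benzyloxy)phenyl]propan-2-ol, via arylmagnesium bromide 3 (not isolated)
Conditions: Mg, THF, reflux; then CuI (10 mol %), 2, −30 → 0 °C; aq NH4Cl
Reagents that add atoms: none
Why: Copper-catalysed SN2 opening of a terminal epoxide by an aryl Grignard reagent occurs at the unsubstituted CH2 carbon, so the C–O stereocentre of 2 is not touched and becomes the (R)-carbinol of 4.

**Step 2**
Reactants: 4 (R)-1-[3,5-bis(benzyloxy)phenyl]propan-2-ol; 2 (R)-propylene oxide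
Product: 5 (R)-1-[3,5-bis(benzyloxy)phenyl]propan-2-yl (R)-3-hydroxybutanoate
Conditions: 4 (3 equiv, excess recovered), 2 (1 equiv), Co2(CO)8 (5 mol %), 3-hydroxypyridine (10 mol %), CO (40 bar), THF, 60 °C
Reagents that add atoms: carbon monoxide, [C-]#[O+]
Why: Proposed new method: Co2(CO)8 and 3-hydroxypyridine generate tetracarbonylcobaltate, which opens the pyridinol-hydrogen-bonded epoxide 2 by SN2 attack at its CH2 carbon; CO insertion gives a 3-hydroxybutanoyl cobalt tetracarbonyl, and alcoholysis of this acyl by the secondary hydroxyl of 4 releases ester 5 and HCo(CO)4, which returns the cobaltate. The closest known reaction is the cobalt-catalysed methoxycarbonylation of terminal epoxides run in methanol, and the same catalyst pair is known to build poly(3-hydroxybutanoate) from propylene oxide and CO through acyl capture by a secondary chain-end hydroxyl, which indicates that a secondary alcohol is a competent acyl acceptor; new here is a complex secondary alcohol used in modest excess instead of as solvent. No ring is closed. No stereocentre is created: the oxygen-bearing carbon of 2 is never a reacting centre, so its (R) configuration passes unchanged into C3 of the hydroxybutanoate, and the carbinol of 4 is acylated at oxygen with retention. The step needs attack at the terminal epoxide carbon (secured by the steric bias of SN2 opening of a monosubstituted epoxide, which excludes the branched 3-hydroxy-2-methylpropanoate) and capture of the acyl by 4 rather than by the hydroxyl of 5 or by its own hydroxyl to give the beta-lactone (secured by keeping 4 in threefold excess over 2 and stopping at full epoxide conversion).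

**Step 3**
Reactants: 5 (R)-1-[3,5-bis(benzyloxy)phenyl]propan-2-yl (R)-3-hydroxybutanoate (one portion)
Product: 6 (R)-1-[3,5-bis(benzyloxy)phenyl]propan-2-yl (R)-3-{[(benzyloxy)carbonyl]oxy}butanoate
Conditions: CbzCl, pyridine, DMAP (cat.), CH2Cl2, 0 °C → rt
Reagents that add atoms: benzyl chloroformate, O=C(Cl)OCc1ccccc1
Why: DMAP-catalysed O-acylation of the secondary alcohol by a chloroformate gives the benzyl carbonate without touching the stereocentre; this group should survive chloroiminium and chlorite conditions and falls in the final hydrogenolysis.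

**Step 4**
Reactants: 6 (R)-1-[3,5-bis(benzyloxy)phenyl]propan-2-yl (R)-3-{[(benzyloxy)carbonyl]oxy}butanoate
Product: 8 (R)-1-[3,5-bis(benzyloxy)-2-formylphenyl]propan-2-yl (R)-3-{[(benzyloxy)carbonyl]oxy}butanoate, via aryl iminium chloride 7 (not isolated)
Conditions: POCl3, DMF, 0 → 50 °C; then aq NaOAc, rt
Reagents that add atoms: N,N-dimethylformamide, CN(C)C=O; water, O
Why: Vilsmeier–Haack formylation of a 5-alkylresorcinol diether goes to the ring carbon next to the side chain (para to one benzyloxy group, ortho to the other), the position between the two benzyloxy groups being the more shielded one, while ester, carbonate and benzyl ethers are inert to the chloroiminium reagent.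

**Step 5**
Reactants: 8 (R)-1-[3,5-bis(benzyloxy)-2-formylphenyl]propan-2-yl (R)-3-{[(benzyloxy)carbonyl]oxy}butanoate
Product: 9 2,4-bis(benzyloxy)-6-[(R)-2-({(R)-3-[(benzyloxycarbonyl)oxy]butanoyl}oxy)propyl]benzoic acid
Conditions: NaClO2, NaH2PO4, 2-methyl-2-butene, t-BuOH/THF/H2O, 0 °C → rt
Reagents that add atoms: sodium chlorite, [Na+].[O-]Cl=O
Why: Pinnick oxidation converts the aryl aldehyde to the acid under buffered conditions, with 2-methyl-2-butene trapping HOCl before it can chlorinate the electron-rich ring.

**Step 6**
Reactants: 9 2,4-bis(benzyloxy)-6-[(R)-2-({(R)-3-[(benzyloxycarbonyl)oxy]butanoyl}oxy)propyl]benzoic acid; 5 (R)-1-[3,5-bis(benzyloxy)phenyl]propan-2-yl (R)-3-hydroxybutanoate (second portion)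
Product: 11 (R)-4-{[(R)-1-[3,5-bis(benzyloxy)phenyl]propan-2-yl]oxy}-4-oxobutan-2-yl 2,4-bis(benzyloxy)-6-[(R)-2-({(R)-3-[(benzyloxycarbonyl)oxy]butanoyl}oxy)propyl]benzoate, via acid chloride 10 (not isolated)
Conditions: (COCl)2, DMF (cat.), CH2Cl2, 0 °C → rt, evaporate; then 5, Et3N, DMAP, CH2Cl2, 0 → 40 °C
Reagents that add atoms: none
Why: DMAP-catalysed acylation of a secondary alcohol by an aroyl chloride forms the aryl ester with retention at the carbinol carbon of 5, since only its O–H bond reacts, and the electron-rich 2,4-dialkoxy ring gives the acyl donor enough acylium character to overcome its two ortho substituents.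

**Step 7**
Reactants: 11 (the tetra-O-benzyl, O-benzyloxycarbonyl derivative of the target)
Product: 12 Hansforester J
Conditions: H2 (1 atm), Pd/C (10 % Pd on carbon), EtOAc/EtOH, rt
Reagents that add atoms: none
Why: Palladium-catalysed hydrogenolysis cleaves the four aryl benzyl ethers and the benzyl carbonate (with loss of CO2) in one operation, while the esters, whose alkyl C–O bonds are homobenzylic and not benzylic, and the four stereocentres are left alone.

**Compound list**
1 | 1,3-bis(benzyloxy)-5-bromobenzene | Brc1cc(OCc2ccccc2)cc(OCc2ccccc2)c1 | starting material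
2 | (R)-propylene oxide | C[C@@H]1CO1 | starting material
3 | [3,5-bis(benzyloxy)phenyl]magnesium bromide | Br[Mg]c1cc(OCc2ccccc2)cc(OCc2ccccc2)c1 | intermediate
4 | (R)-1-[3,5-bis(benzyloxy)phenyl]propan-2-ol | C[C@@H](O)Cc1cc(OCc2ccccc2)cc(OCc2ccccc2)c1 | intermediate
5 | (R)-1-[3,5-bis(benzyloxy)phenyl]propan-2-yl (R)-3-hydroxybutanoate | C[C@H](Cc1cc(OCc2ccccc2)cc(OCc2ccccc2)c1)OC(=O)C[C@@H](C)O | intermediate
6 | (R)-1-[3,5-bis(benzyloxy)phenyl]propan-2-yl (R)-3-{[(benzyloxy)carbonyl]oxy}butanoate | C[C@H](Cc1cc(OCc2ccccc2)cc(OCc2ccccc2)c1)OC(=O)C[C@@H](C)OC(=O)OCc1ccccc1 | intermediate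
7 | aryl iminium chloride: N-{[2,4-bis(benzyloxy)-6-((R)-2-acyloxypropyl)phenyl]methylidene}-N-methylmethanaminium chloride, acyl = (R)-3-[(benzyloxycarbonyl)oxy]butanoyl | C[C@H](Cc1cc(OCc2ccccc2)cc(OCc2ccccc2)c1C=[N+](C)C)OC(=O)C[C@@H](C)OC(=O)OCc1ccccc1.[Cl-] | intermediate
8 | (R)-1-[3,5-bis(benzyloxy)-2-formylphenyl]propan-2-yl (R)-3-{[(benzyloxy)carbonyl]oxy}butanoate | C[C@H](Cc1cc(OCc2ccccc2)cc(OCc2ccccc2)c1C=O)OC(=O)C[C@@H](C)OC(=O)OCc1ccccc1 | intermediate
9 | 2,4-bis(benzyloxy)-6-[(R)-2-({(R)-3-[(benzyloxycarbonyl)oxy]butanoyl}oxy)propyl]benzoic acid | C[C@H](Cc1cc(OCc2ccccc2)cc(OCc2ccccc2)c1C(=O)O)OC(=O)C[C@@H](C)OC(=O)OCc1ccccc1 | intermediate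
10 | 2,4-bis(benzyloxy)-6-[(R)-2-({(R)-3-[(benzyloxycarbonyl)oxy]butanoyl}oxy)propyl]benzoyl chloride | C[C@H](Cc1cc(OCc2ccccc2)cc(OCc2ccccc2)c1C(=O)Cl)OC(=O)C[C@@H](C)OC(=O)OCc1ccccc1 | intermediate
11 | (R)-4-{[(R)-1-[3,5-bis(benzyloxy)phenyl]propan-2-yl]oxy}-4-oxobutan-2-yl 2,4-bis(benzyloxy)-6-[(R)-2-({(R)-3-[(benzyloxycarbonyl)oxy]butanoyl}oxy)propyl]benzoate | C[C@H](Cc1cc(OCc2ccccc2)cc(OCc2ccccc2)c1)OC(=O)C[C@@H](C)OC(=O)c1c(OCc2ccccc2)cc(OCc2ccccc2)cc1C[C@@H](C)OC(=O)C[C@@H](C)OC(=O)OCc1ccccc1 | intermediate
12 | Hansforester J | C[C@H](Cc1cc(O)cc(O)c1)OC(=O)C[C@@H](C)OC(=O)c1c(O)cc(O)cc1C[C@@H](C)OC(=O)C[C@@H](C)O | target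

**Step count**
Total steps: 7. Longest linear sequence: 7 steps (1 → 4 → 5 → 6 → 8 → 9 → 11 → 12), with 5 entering a second time in step 6.

**Steps most likely to fail**

Step 2. Alcoholysis of the acylcobalt by the hindered secondary alcohol may be slow. The acyl would then be taken by the hydroxyl of the product (oligomeric hydroxybutanoates) or by its own hydroxyl (beta-lactone), and the epoxide may drain away by isomerisation to acetone. The fallback sets out from 2 and uses known chemistry. Ring-expanding carbonylation of 2 with [(salph)Al(THF)2][Co(CO)4] under CO should give (R)-beta-butyrolactone F1, with cobaltate attack at CH2 and the stereocentre unchanged. F1 is then opened at the acyl–oxygen bond by an excess of 4 with catalytic TfOH in toluene at room temperature, the known acid-catalysed O-acyl ring opening of beta-butyrolactone by alcohols. This leaves the stereocentre untouched and comes back to the route at 5.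

Step 6. Acyl transfer to the di-ortho-substituted aroyl chloride may be too slow. Base-induced elimination of the beta-acyloxy esters to crotonates, or attack of the neighbouring side-chain ester on the activated carboxyl with loss of unit D, could then take over. The fallback reverses the polarity: the carboxylate of 9 becomes the nucleophile in a Mitsunobu esterification, the standard answer to hindered resorcylate esters, which inverts the carbinol carbon. It sets out from 4 and 9. Carbinol 4, commercial (S)-propylene oxide (C[C@H]1CO1) and CO, under the conditions adopted for step 2, should give (R)-1-[3,5-bis(benzyloxy)phenyl]propan-2-yl (S)-3-hydroxybutanoate F2. Treatment of 9 and F2 with PPh3 and DIAD in toluene at 0 °C → rt should then give the (R)-configured ester by SN2 inversion and comes back to the route at 11.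

Step 4. The weakly electrophilic chloroiminium ion may react sluggishly at the ring position flanked by the branched side chain. Forcing it by heat invites cleavage of benzyl ethers by HCl and attack at the position between the two benzyloxy groups. The fallback sets out from 6 and replaces formylation and oxidation by halogenation and carbonylation. Iodination with NIS and catalytic TFA in MeCN at 0 °C, a much faster substitution at the same position, should give (R)-1-[3,5-bis(benzyloxy)-2-iodophenyl]propan-2-yl (R)-3-{[(benzyloxy)carbonyl]oxy}butanoate F3. Palladium-catalysed hydroxycarbonylation of F3 (Pd(OAc)2, Xantphos, CO, Et3N, H2O, DMF, 60 °C) should then give the acid directly. This bypasses 8 and step 5 and comes back to the route at 9.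

**Further compounds**
F1 | step 2 | (R)-beta-butyrolactone, (R)-4-methyloxetan-2-one | C[C@@H]1CC(=O)O1
F2 | step 6 | (R)-1-[3,5-bis(benzyloxy)phenyl]propan-2-yl (S)-3-hydroxybutanoate | C[C@H](Cc1cc(OCc2ccccc2)cc(OCc2ccccc2)c1)OC(=O)C[C@H](C)O
F3 | step 4 | (R)-1-[3,5-bis(benzyloxy)-2-iodophenyl]propan-2-yl (R)-3-{[(benzyloxy)carbonyl]oxy}butanoate | C[C@H](Cc1cc(OCc2ccccc2)cc(OCc2ccccc2)c1I)OC(=O)C[C@@H](C)OC(=O)OCc1ccccc1
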